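**Retrosynthetic overview**

1. The target is cut at the C3 ester and the N-Boc/O-silyl groups, giving an N-Boc 3-hydroxy-cis-decahydroquinoline with the full C5 side chain; this comes from hydrogenation of a ring-B 1,3-diene (C5=C6, C7=C8), which sets C5 and frees O3.
2. The ring-B diene comes from a one-operation Michael/Wittig annulation of allylidenetriphenylphosphorane (C6–C7–C8) onto a monocyclic ring-A ketone: C8–C8a by conjugate addition, C5=C6 by intramolecular olefination.
3. Enabling feature: in ring A the unit N1–C8a=C4a–C5(=O) is an N-Boc vinylogous amide, so the enamide carbon C8a (β-carbon) and the exocyclic ketone carbon C5 are two electrophiles in a 1,3-relationship across C4a, matched to the γ- and α-carbons of the ylide.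
4. The ring-A ketone comes from aza-Michael addition of an anti 3-amino-2-benzyloxybutyl tosylate (from crotyl alcohol by asymmetric epoxidation and azide opening) to a side-chain ynone (from (R)-2-propyloxirane), then intramolecular C-alkylation (C4–C4a).
5. Ring order: ring A first (step 11), ring B second (step 13). C2/C3 come from the epoxy alcohol, C5' from the epoxide, C8a/C4a from the annulation, C5 from the hydrogenation.

Key step: step 13

Remark: atoms are numbered as in decahydroquinoline (N1, C2–C8a; side chain C1'–C8'); the target is taken as drawn, (2S,3R,4aS,5S,8aR,5'R) with a (2E,4E)-dienoate.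

**Route**

Step 1
Reactants: 1 (E)-but-2-en-1-ol
Product: 2 [(2R,3R)-3-methyloxiran-2-yl]methanol
Conditions: Ti(OiPr)4 (5 mol%), D-(−)-diisopropyl tartrate (6 mol%), t-BuOOH, 4 Å MS, CH2Cl2, −20 °C
Reagents that add atoms: tert-butyl hydroperoxide, CC(C)(C)OO
Why: Sharpless asymmetric epoxidation of a primary allylic alcohol; the D-tartrate/Ti(OiPr)4 catalyst should deliver oxygen to one alkene face and set both epoxide carbons as (2R,3R).

Step 2
Reactants: 2 [(2R,3R)-3-methyloxiran-2-yl]methanol
Product: 3 (2S,3S)-3-azidobutane-1,2-diol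
Conditions: Ti(OiPr)4 (1.2 equiv), Me3SiN3 (2.4 equiv), benzene, 80 °C; dilute aqueous acid work-up; product kept in solution
Reagents that add atoms: azidotrimethylsilane, C[Si](C)(C)N=[N+]=[N-]
Why: Titanium-assisted opening of a 2,3-epoxy alcohol, in which azide should attack C3 of the chelated epoxide with inversion; this sets the nitrogen-bearing carbon (later C2) and leaves the oxygen-bearing carbon (later C3) untouched, giving the anti relationship.

Step 3
Reactants: 3 (2S,3S)-3-azidobutane-1,2-diol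
Product: 4 (2S,3S)-3-azido-2-hydroxybutyl 4-methylbenzenesulfonate
Conditions: TsCl (1.05 equiv), Bu2SnO (2 mol%), Et3N, CH2Cl2, 0 °C to rt
Reagents that add atoms: 4-methylbenzenesulfonyl chloride, Cc1ccc(cc1)S(=O)(=O)Cl
Why: Tin-acetal-catalysed sulfonylation of a 1,2-diol should activate only the primary hydroxyl (later C4); no stereocentre is touched.

Step 4
Reactants: 4 (2S,3S)-3-azido-2-hydroxybutyl 4-methylbenzenesulfonate
Product: 5 (2S,3S)-3-azido-2-(benzyloxy)butyl 4-methylbenzenesulfonate
Conditions: benzyl 2,2,2-trichloroacetimidate (1.5 equiv), TfOH (5 mol%), CH2Cl2/cyclohexane, 0 °C to rt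
Reagents that add atoms: benzyl 2,2,2-trichloroacetimidate, N=C(OCc1ccccc1)C(Cl)(Cl)Cl
Why: Acid-catalysed O-benzylation with a trichloroacetimidate avoids base, so the β-tosyloxy alcohol should not close to an epoxide.

Step 5
Reactants: 6 5-bromopent-1-ene; 7 (2R)-2-propyloxirane
Product: 9 (4R)-dec-9-en-4-ol, via pent-4-enylmagnesium bromide 8 (not isolated)
Conditions: Mg turnings, THF, rt; then CuI (10 mol%), 7, THF, −30 to 0 °C; aq. NH4Cl
Reagents that add atoms: none
Why: Copper-catalysed Grignard opening of a terminal epoxide at its CH2 carbon; the carbinol stereocentre (later C5') is carried over unchanged from the epoxide.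

Step 6
Reactants: 9 (4R)-dec-9-en-4-ol
Product: 10 tert-butyl[(4R)-dec-9-en-4-yloxy]dimethylsilane
Conditions: TBSCl, imidazole, DMF, rt
Reagents that add atoms: tert-butyl(chloro)dimethylsilane, CC(C)(C)[Si](C)(C)Cl
Why: Standard silylation of a secondary alcohol; the silyl ether should survive every later step up to the final acidolysis.

Step 7
Reactants: 10 tert-butyl[(4R)-dec-9-en-4-yloxy]dimethylsilane
Product: 12 (6R)-6-{[tert-butyl(dimethyl)silyl]oxy}nonanal, via ozonide 11 (not isolated)
Conditions: O3, CH2Cl2, −78 °C; then PPh3, −78 °C to rt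
Reagents that add atoms: ozone, [O-][O+]=O
Why: Ozonolysis with reductive work-up should cut the terminal alkene to the aldehyde whose carbon becomes C5.

Step 8
Reactants: 12 (6R)-6-{[tert-butyl(dimethyl)silyl]oxy}nonanal; 13 ethynylmagnesium bromide
Product: 14 (8R)-8-{[tert-butyl(dimethyl)silyl]oxy}undec-1-yn-3-ol (both C3 epimers)
Conditions: 13 (0.5 M in THF), THF, 0 °C; aq. NH4Cl
Reagents that add atoms: none
Why: Grignard addition to an aldehyde brings in the two carbons that become C4a and C8a; the new carbinol centre is oxidised in the next step.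

Step 9
Reactants: 14 (8R)-8-{[tert-butyl(dimethyl)silyl]oxy}undec-1-yn-3-ol
Product: 15 (8R)-8-{[tert-butyl(dimethyl)silyl]oxy}undec-1-yn-3-one
Conditions: 2-iodoxybenzoic acid (IBX), EtOAc, 75 °C
Reagents that add atoms: none
Why: Oxidation of a propargylic alcohol to the terminal ynone; the only stereocentre is remote and not epimerisable.

Step 10
Reactants: 5 (2S,3S)-3-azido-2-(benzyloxy)butyl 4-methylbenzenesulfonate; 15 (8R)-8-{[tert-butyl(dimethyl)silyl]oxy}undec-1-yn-3-one
Product: 18 (2S,3S)-2-(benzyloxy)-3-{[(1Z,8R)-8-{[tert-butyl(dimethyl)silyl]oxy}-3-oxoundec-1-en-1-yl]amino}butyl 4-methylbenzenesulfonate, via iminophosphorane 16 (not isolated), via amine 17 (not isolated)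
Conditions: PPh3 (1.0 equiv), THF, rt; H2O, 50 °C; then 15, EtOH, rt
Reagents that add atoms: none
Why: Staudinger reduction followed by aza-Michael addition of the primary amine to the terminal ynone should give the hydrogen-bonded (Z)-enaminone and join N1 to C8a with full regiocontrol.

Step 11
Reactants: 18 (2S,3S)-2-(benzyloxy)-3-{[(1Z,8R)-8-{[tert-butyl(dimethyl)silyl]oxy}-3-oxoundec-1-en-1-yl]amino}butyl 4-methylbenzenesulfonate
Product: 19 (6R)-1-[(5R,6S)-5-(benzyloxy)-6-methyl-1,4,5,6-tetrahydropyridin-3-yl]-6-{[tert-butyl(dimethyl)silyl]oxy}nonan-1-one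
Conditions: Cs2CO3, MeCN, 80 °C
Reagents that add atoms: none
Why: Intramolecular C-alkylation of a secondary enaminone (6-(enolendo)-exo-tet) should close ring A through C4–C4a, since N- or O-alkylation would need a four- or eight-membered ring; alkylative cyclisations of ω-haloalkyl enaminones to 3-acyl-tetrahydropyridines are close precedent.

Step 12
Reactants: 19 (6R)-1-[(5R,6S)-5-(benzyloxy)-6-methyl-1,4,5,6-tetrahydropyridin-3-yl]-6-{[tert-butyl(dimethyl)silyl]oxy}nonan-1-one
Product: 20 tert-butyl (2S,3R)-3-(benzyloxy)-5-[(6R)-6-{[tert-butyl(dimethyl)silyl]oxy}nonanoyl]-2-methyl-3,4-dihydropyridine-1(2H)-carboxylate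
Conditions: Boc2O, DMAP (cat.), Et3N, MeCN, rt
Reagents that add atoms: di-tert-butyl dicarbonate, CC(C)(C)OC(=O)OC(=O)OC(C)(C)C
Why: N-acylation of the vinylogous amide removes the acidic N–H, raises the electrophilicity of C8a and introduces the A(1,3) strain that later controls the face of attack at C8a.

Step 13
Reactants: 20 tert-butyl (2S,3R)-3-(benzyloxy)-5-[(6R)-6-{[tert-butyl(dimethyl)silyl]oxy}nonanoyl]-2-methyl-3,4-dihydropyridine-1(2H)-carboxylate; 21 triphenyl(prop-2-en-1-yl)phosphonium bromide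
Product: 24 tert-butyl (2S,3R,4aS,8aR)-3-(benzyloxy)-5-[(5R)-5-{[tert-butyl(dimethyl)silyl]oxy}octyl]-2-methyl-3,4,4a,8a-tetrahydroquinoline-1(2H)-carboxylate, via allylidene ylide 22 (not isolated), via keto ylide 23 (not isolated)
Conditions: 21 (2.5 equiv), NaN(SiMe3)2, THF, −78 to 0 °C; then 20, −78 °C to reflux
Reagents that add atoms: none
Why: Proposed new method: the γ-carbon (C8) of the allylic ylide 22 should add in conjugate fashion to C8a of the N-Boc vinylogous amide 20, proton transfer from C8 to the enolate should regenerate an allylic ylide (23), and its ylide carbon C6 should then olefinate the ketone C5 intramolecularly, so that the C8–C8a bond and the C5=C6 bond arise in one operation; the closest known reaction is the Michael/Wittig cyclohexadiene annulation of simple α,β-unsaturated ketones with allylidenetriphenylphosphorane, which has not been run on a β-amido enone. Ring B closes in the Wittig step as a 6-exo-trig attack of C6 on the exocyclic C5 carbonyl, followed by collapse of the oxaphosphetane. C8a is set in the conjugate addition: A(1,3) strain with the Boc group holds the C2 methyl pseudoaxial, and stereoelectronically preferred axial attack on the half-chair places C8 cis to that methyl, as in cuprate additions to 2-substituted N-acyl-2,3-dihydro-4-pyridones. C4a is set by protonation of the enolate under equilibrating conditions: only the epimer with an equatorial acyl group cis to the axial C8a chain can reach the six-membered Wittig transition state (the trans epimer would hold the two arms anti and clash with the axial C3 benzyloxy group), so the ring fusion should be cis. The step needs 1,4- over 1,2-addition and γ- over α-attack of the ylide; the N1 lone pair and the α-branch at C4a make the C5 carbonyl a poor Wittig partner, C8a is an unhindered CH, and semi-stabilised allylic ylides add to enones through their unhindered γ-terminus.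

Step 14
Reactants: 24 tert-butyl (2S,3R,4aS,8aR)-3-(benzyloxy)-5-[(5R)-5-{[tert-butyl(dimethyl)silyl]oxy}octyl]-2-methyl-3,4,4a,8a-tetrahydroquinoline-1(2H)-carboxylate
Product: 25 tert-butyl (2S,3R,4aS,5S,8aR)-5-[(5R)-5-{[tert-butyl(dimethyl)silyl]oxy}octyl]-3-hydroxy-2-methyloctahydroquinoline-1(2H)-carboxylate
Conditions: H2 (1 atm), Pd/C (10 wt%), EtOAc, rt
Reagents that add atoms: none
Why: Heterogeneous hydrogenation should saturate the diene and cleave the benzyl ether in one operation; hydrogen should reach C5 from the convex face, anti to the pseudoaxial C4 on the neighbouring C4a, which puts H5 cis to H4a.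

Step 15
Reactants: 26 (2E)-hex-2-enal; 27 propanedioic acid
Product: 29 (2E,4E)-octa-2,4-dienoic acid, via alkylidenemalonic acid 28 (not isolated)
Conditions: pyridine, piperidine (cat.), 90 °C
Reagents that add atoms: none
Why: Doebner-modified Knoevenagel condensation; decarboxylation of the alkylidenemalonic acid should give the (E)-configured new double bond, while the second (E)-alkene comes from the enal.

Step 16
Reactants: 25 tert-butyl (2S,3R,4aS,5S,8aR)-5-[(5R)-5-{[tert-butyl(dimethyl)silyl]oxy}octyl]-3-hydroxy-2-methyloctahydroquinoline-1(2H)-carboxylate; 29 (2E,4E)-octa-2,4-dienoic acid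
Product: 31 tert-butyl (2S,3R,4aS,5S,8aR)-5-[(5R)-5-{[tert-butyl(dimethyl)silyl]oxy}octyl]-2-methyl-3-{[(2E,4E)-octa-2,4-dienoyl]oxy}octahydroquinoline-1(2H)-carboxylate, via mixed anhydride 30 (not isolated)
Conditions: 2,4,6-trichlorobenzoyl chloride, Et3N, THF, rt; then 25, DMAP, toluene, rt to 60 °C
Reagents that add atoms: none
Why: Yamaguchi esterification acylates the C3 hydroxyl with retention, so the (3R) centre set in step 1 is kept.

Step 17
Reactants: 31 tert-butyl (2S,3R,4aS,5S,8aR)-5-[(5R)-5-{[tert-butyl(dimethyl)silyl]oxy}octyl]-2-methyl-3-{[(2E,4E)-octa-2,4-dienoyl]oxy}octahydroquinoline-1(2H)-carboxylate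
Product: 32 lepadin H, (2S,3R,4aS,5S,8aR)-5-[(5R)-5-hydroxyoctyl]-2-methyldecahydroquinolin-3-yl (2E,4E)-octa-2,4-dienoate
Conditions: TFA/CH2Cl2/H2O (10:10:1), 0 °C to rt; aq. NaHCO3
Reagents that add atoms: none
Why: Acidolysis should remove the Boc group and the secondary silyl ether together without touching the dienoate; O-to-N acyl shift is not expected because the equatorial C3 oxygen is anti to N1.

**Compound list**

1 | (E)-but-2-en-1-ol | C/C=C/CO | starting material
2 | [(2R,3R)-3-methyloxiran-2-yl]methanol | C[C@H]1O[C@@H]1CO | intermediate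
3 | (2S,3S)-3-azidobutane-1,2-diol | [N-]=[N+]=N[C@@H](C)[C@H](O)CO | intermediate
4 | (2S,3S)-3-azido-2-hydroxybutyl 4-methylbenzenesulfonate | [N-]=[N+]=N[C@@H](C)[C@H](O)COS(=O)(=O)c1ccc(C)cc1 | intermediate
5 | (2S,3S)-3-azido-2-(benzyloxy)butyl 4-methylbenzenesulfonate | [N-]=[N+]=N[C@@H](C)[C@H](OCc1ccccc1)COS(=O)(=O)c1ccc(C)cc1 | intermediate
6 | 5-bromopent-1-ene | C=CCCCBr | starting material
7 | (2R)-2-propyloxirane | CCC[C@@H]1CO1 | starting material
8 | pent-4-enylmagnesium bromide | C=CCCC[Mg]Br | intermediate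
9 | (4R)-dec-9-en-4-ol | C=CCCCC[C@H](O)CCC | intermediate
10 | tert-butyl[(4R)-dec-9-en-4-yloxy]dimethylsilane | C=CCCCC[C@H](O[Si](C)(C)C(C)(C)C)CCC | intermediate
11 | 3-[(5R)-5-{[tert-butyl(dimethyl)silyl]oxy}octyl]-1,2,4-trioxolane (ozonide, ring carbon unassigned) | O1OC(CCCC[C@H](O[Si](C)(C)C(C)(C)C)CCC)OC1 | intermediate
12 | (6R)-6-{[tert-butyl(dimethyl)silyl]oxy}nonanal | O=CCCCC[C@H](O[Si](C)(C)C(C)(C)C)CCC | intermediate
13 | ethynylmagnesium bromide | C#C[Mg]Br | starting material
14 | (8R)-8-{[tert-butyl(dimethyl)silyl]oxy}undec-1-yn-3-ol (both C3 epimers) | C#CC(O)CCCC[C@H](O[Si](C)(C)C(C)(C)C)CCC | intermediate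
15 | (8R)-8-{[tert-butyl(dimethyl)silyl]oxy}undec-1-yn-3-one | C#CC(=O)CCCC[C@H](O[Si](C)(C)C(C)(C)C)CCC | intermediate
16 | (2S,3S)-2-(benzyloxy)-3-[(triphenyl-λ5-phosphanylidene)amino]butyl 4-methylbenzenesulfonate | c1ccccc1P(c1ccccc1)(c1ccccc1)=N[C@@H](C)[C@H](OCc1ccccc1)COS(=O)(=O)c1ccc(C)cc1 | intermediate
17 | (2S,3S)-3-amino-2-(benzyloxy)butyl 4-methylbenzenesulfonate | N[C@@H](C)[C@H](OCc1ccccc1)COS(=O)(=O)c1ccc(C)cc1 | intermediate
18 | (2S,3S)-2-(benzyloxy)-3-{[(1Z,8R)-8-{[tert-butyl(dimethyl)silyl]oxy}-3-oxoundec-1-en-1-yl]amino}butyl 4-methylbenzenesulfonate | CCC[C@@H](O[Si](C)(C)C(C)(C)C)CCCCC(=O)/C=C\N[C@@H](C)[C@H](OCc1ccccc1)COS(=O)(=O)c1ccc(C)cc1 | intermediate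
19 | (6R)-1-[(5R,6S)-5-(benzyloxy)-6-methyl-1,4,5,6-tetrahydropyridin-3-yl]-6-{[tert-butyl(dimethyl)silyl]oxy}nonan-1-one | c1ccccc1CO[C@@H]2CC(C(=O)CCCC[C@H](O[Si](C)(C)C(C)(C)C)CCC)=CN[C@H]2C | intermediate
20 | tert-butyl (2S,3R)-3-(benzyloxy)-5-[(6R)-6-{[tert-butyl(dimethyl)silyl]oxy}nonanoyl]-2-methyl-3,4-dihydropyridine-1(2H)-carboxylate | c1ccccc1CO[C@@H]2CC(C(=O)CCCC[C@H](O[Si](C)(C)C(C)(C)C)CCC)=CN(C(=O)OC(C)(C)C)[C@H]2C | intermediate
21 | triphenyl(prop-2-en-1-yl)phosphonium bromide | C=CC[P+](c1ccccc1)(c1ccccc1)c1ccccc1.[Br-] | starting material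
22 | triphenyl(prop-2-en-1-ylidene)-λ5-phosphane | C=CC=P(c1ccccc1)(c1ccccc1)c1ccccc1 | intermediate
23 | tert-butyl (2S,3R,5R,6R)-3-(benzyloxy)-5-[(6R)-6-{[tert-butyl(dimethyl)silyl]oxy}nonanoyl]-2-methyl-6-[(1Z)-3-(triphenyl-λ5-phosphanylidene)prop-1-en-1-yl]piperidine-1-carboxylate | c1ccccc1CO[C@@H]2C[C@@H](C(=O)CCCC[C@H](O[Si](C)(C)C(C)(C)C)CCC)[C@@H](/C=C\C=P(c3ccccc3)(c3ccccc3)c3ccccc3)N(C(=O)OC(C)(C)C)[C@H]2C | intermediate
24 | tert-butyl (2S,3R,4aS,8aR)-3-(benzyloxy)-5-[(5R)-5-{[tert-butyl(dimethyl)silyl]oxy}octyl]-2-methyl-3,4,4a,8a-tetrahydroquinoline-1(2H)-carboxylate | c1ccccc1CO[C@@H]2C[C@H]3C(CCCC[C@H](O[Si](C)(C)C(C)(C)C)CCC)=CC=C[C@H]3N(C(=O)OC(C)(C)C)[C@H]2C | intermediate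
25 | tert-butyl (2S,3R,4aS,5S,8aR)-5-[(5R)-5-{[tert-butyl(dimethyl)silyl]oxy}octyl]-3-hydroxy-2-methyloctahydroquinoline-1(2H)-carboxylate | O[C@@H]1C[C@H]2[C@@H](CCCC[C@H](O[Si](C)(C)C(C)(C)C)CCC)CCC[C@H]2N(C(=O)OC(C)(C)C)[C@H]1C | intermediate
26 | (2E)-hex-2-enal | CCC/C=C/C=O | starting material
27 | propanedioic acid | OC(=O)CC(=O)O | starting material
28 | 2-[(2E)-hex-2-en-1-ylidene]propanedioic acid | CCC/C=C/C=C(C(=O)O)C(=O)O | intermediate
29 | (2E,4E)-octa-2,4-dienoic acid | CCC/C=C/C=C/C(=O)O | intermediate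
30 | (2E,4E)-octa-2,4-dienoic 2,4,6-trichlorobenzoic anhydride | CCC/C=C/C=C/C(=O)OC(=O)c1c(Cl)cc(Cl)cc1Cl | intermediate
31 | tert-butyl (2S,3R,4aS,5S,8aR)-5-[(5R)-5-{[tert-butyl(dimethyl)silyl]oxy}octyl]-2-methyl-3-{[(2E,4E)-octa-2,4-dienoyl]oxy}octahydroquinoline-1(2H)-carboxylate | CCC/C=C/C=C/C(=O)O[C@@H]1C[C@H]2[C@@H](CCCC[C@H](O[Si](C)(C)C(C)(C)C)CCC)CCC[C@H]2N(C(=O)OC(C)(C)C)[C@H]1C | intermediate
32 | lepadin H, (2S,3R,4aS,5S,8aR)-5-[(5R)-5-hydroxyoctyl]-2-methyldecahydroquinolin-3-yl (2E,4E)-octa-2,4-dienoate | CCC/C=C/C=C/C(=O)O[C@@H]1C[C@H]2[C@@H](CCCC[C@H](O)CCC)CCC[C@H]2N[C@H]1C | target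

**Step count and risks**

Total step count: 17. Longest linear sequence: 12 steps (steps 5 to 14, then 16 and 17, from 6 and 7).

Steps most likely to fail:

Step 13 (proposed new method). The ylide may attack the C5 carbonyl directly, react through its α-carbon, or merely enolise the ketone at C1', so that no conjugate addition at C8a takes place; the addition may also come from the wrong face. The fallback sets out from 20 and comes back at 25, and forms the two ring-B bonds in separate, known operations. Compound 20 would be treated with but-3-enylmagnesium bromide and CuBr·SMe2 (cat.) in THF at −78 °C. This copper-mediated conjugate addition to N-acyl vinylogous amides is known to go cis to the C2 substituent and, after equilibration of the acyl group (DBU, cat.), should give the butenyl ketone F1. Wittig methylenation of the C5 ketone (methyltriphenylphosphonium bromide, KOtBu, toluene, 80 °C) should give the diene F2. Ring-closing metathesis with the second-generation Grubbs catalyst (CH2Cl2, 40 °C) should then close ring B as the C5=C6 cyclohexene F3 with loss of ethene. Hydrogenation of F3 under the conditions of step 14 should give 25.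

Step 14. Hydrogen delivery to C5 may be poorly face-selective, and the C5=C6 bond may migrate into the ring fusion on the metal surface, which would erase the C4a configuration. The fallback sets out from 24 and comes back at 25, and replaces surface delivery by thermodynamically controlled radical hydrogen-atom transfer. Treatment of 24 with Mn(dpm)3 (tris(2,2,6,6-tetramethylheptane-3,5-dionato)manganese, cat.), PhSiH3 and t-BuOOH in i-PrOH at rt should reduce the diene stepwise through a tertiary C5 radical that takes up hydrogen to give the more stable equatorial side chain (the natural configuration in N-acyl cis-decahydroquinolines), giving the saturated benzyl ether F4. Hydrogenolysis of F4 (H2, Pd(OH)2/C, EtOH) should then give 25.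

Step 16. Acyl transfer to the hindered C3 hydroxyl, flanked by the N-Boc-bearing C2, may be slow, and the activated dienoyl unit may isomerise or deconjugate before it is transferred. The fallback sets out from 25 and comes back at 31, and builds the dienoate on the oxygen instead of transferring it. Acylation of 25 with the small diethylphosphonoacetic acid (DCC, DMAP, CH2Cl2) should give the phosphonoacetate F5. Horner–Wadsworth–Emmons olefination of F5 with (2E)-hex-2-enal 26 (LiCl, DBU, MeCN, rt) should then form the (2E,4E)-dienoate directly and give 31.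

Further compounds
F1 | step 13 | tert-butyl (2S,3R,5R,6R)-3-(benzyloxy)-6-(but-3-en-1-yl)-5-[(6R)-6-{[tert-butyl(dimethyl)silyl]oxy}nonanoyl]-2-methylpiperidine-1-carboxylate | c1ccccc1CO[C@@H]2C[C@@H](C(=O)CCCC[C@H](O[Si](C)(C)C(C)(C)C)CCC)[C@@H](CCC=C)N(C(=O)OC(C)(C)C)[C@H]2C
F2 | step 13 | tert-butyl (2S,3R,5S,6R)-3-(benzyloxy)-6-(but-3-en-1-yl)-5-[(7R)-7-{[tert-butyl(dimethyl)silyl]oxy}dec-1-en-2-yl]-2-methylpiperidine-1-carboxylate | c1ccccc1CO[C@@H]2C[C@@H](C(=C)CCCC[C@H](O[Si](C)(C)C(C)(C)C)CCC)[C@@H](CCC=C)N(C(=O)OC(C)(C)C)[C@H]2C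
F3 | step 13 | tert-butyl (2S,3R,4aS,8aR)-3-(benzyloxy)-5-[(5R)-5-{[tert-butyl(dimethyl)silyl]oxy}octyl]-2-methyl-3,4,4a,7,8,8a-hexahydroquinoline-1(2H)-carboxylate | c1ccccc1CO[C@@H]2C[C@H]3C(CCCC[C@H](O[Si](C)(C)C(C)(C)C)CCC)=CCC[C@H]3N(C(=O)OC(C)(C)C)[C@H]2C
F4 | step 14 | tert-butyl (2S,3R,4aS,5S,8aR)-3-(benzyloxy)-5-[(5R)-5-{[tert-butyl(dimethyl)silyl]oxy}octyl]-2-methyloctahydroquinoline-1(2H)-carboxylate | c1ccccc1CO[C@@H]2C[C@H]3[C@@H](CCCC[C@H](O[Si](C)(C)C(C)(C)C)CCC)CCC[C@H]3N(C(=O)OC(C)(C)C)[C@H]2C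
F5 | step 16 | tert-butyl (2S,3R,4aS,5S,8aR)-5-[(5R)-5-{[tert-butyl(dimethyl)silyl]oxy}octyl]-3-{[(diethoxyphosphoryl)acetyl]oxy}-2-methyloctahydroquinoline-1(2H)-carboxylate | CCOP(=O)(OCC)CC(=O)O[C@@H]1C[C@H]2[C@@H](CCCC[C@H](O[Si](C)(C)C(C)(C)C)CCC)CCC[C@H]2N(C(=O)OC(C)(C)C)[C@H]1C
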